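**Plan**

- Retrosynthesis: the two aryl O–Si bonds are cut first (protection), then C2–H and C2–aryl of the flavan, which leads back to a chroman-2-one; that lactone is cut at C3–CH2 (benzyl) and C4–Cα (styryl).
- Enabling feature: in 7-methoxycoumarin the C3=C4 bond of the pyranone ring is conjugated to the C2 lactone carbonyl, so C4 (β) accepts an alkenyl nucleophile and C3 (α) becomes the enolate carbon that takes a benzyl electrophile.
- Forward: the benzopyran ring is bought ready-made and no ring is formed. One silylated 4-hydroxybenzaldehyde is divided into the benzyl bromide and, via the alkyne, the (E)-alkenyl-9-BBN; both are joined to the coumarin in one flask, then the C2 aryl group is added, the hemiketal is reduced and the silyl groups are removed.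
- Stereochemistry: C4 from the chiral rhodium–bisphosphine catalyst; C3 from alkylation anti to the C4 group (trans, also the more stable arrangement); C2 from pseudoaxial hydride delivery to the cyclic oxocarbenium ion (aryl equatorial, 2,3-trans and 2,4-cis); the E-alkene from syn hydroboration.

Key step: step 6

Remark on the chemistry: the sense of induction of the (S)-bisphosphine–rhodium catalyst with an alkenyl-9-BBN is assumed to follow that established for aryl transfer to coumarins and cyclic enones, which corresponds to the 4R product here; if it proves opposite, the (R)-ligand is used with no other change.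

Remark on the chemistry: the hemiketal from the aryllithium addition is written in its cyclic form; it may exist largely as the open 2-hydroxyaryl ketone tautomer, and both forms enter the reduction through the same oxocarbenium ion.

**Route**

Step 1
Reactants: 1 4-hydroxybenzaldehyde
Product: 2 4-(triisopropylsilyloxy)benzaldehyde
Conditions: TIPSCl, imidazole, DMF, rt
Reagents that add atoms: chlorotriisopropylsilane, CC(C)[Si](Cl)(C(C)C)C(C)C
Why: Imidazole-promoted O-silylation of the phenol (silyl ether protection); the bulky TIPS ether should survive borohydride, organolithiums at −78 °C and BF3 at low temperature, and is removed by fluoride at the end.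

Step 2
Reactants: 2 4-(triisopropylsilyloxy)benzaldehyde
Product: 3 [4-(triisopropylsilyloxy)phenyl]methanol
Conditions: NaBH4, EtOH/THF, 0 °C
Reagents that add atoms: none
Why: Borohydride reduction of an aromatic aldehyde to the benzylic alcohol, which at 0 °C should leave the aryl silyl ether intact.

Step 3
Reactants: 3 [4-(triisopropylsilyloxy)phenyl]methanol
Product: 4 4-(triisopropylsilyloxy)benzyl bromide
Conditions: CBr4, PPh3, CH2Cl2, 0 °C
Reagents that add atoms: carbon tetrabromide, BrC(Br)(Br)Br
Why: Appel bromination turns the primary benzylic alcohol into the bromide under neutral conditions, avoiding the HBr that could cleave the silyl ether or ionise the electron-rich benzylic position.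

Step 4
Reactants: 2 4-(triisopropylsilyloxy)benzaldehyde
Product: 5 (4-ethynylphenoxy)triisopropylsilane
Conditions: TMSCHN2, LDA, THF, −78 °C → rt
Reagents that add atoms: trimethylsilyldiazomethane, C[Si](C)(C)C=[N+]=[N-]
Why: Colvin rearrangement: lithiated trimethylsilyldiazomethane adds to the aldehyde, Peterson elimination and loss of N2 give an alkylidene carbene that rearranges to the terminal alkyne, all under aprotic conditions that spare the aryl silyl ether.

Step 5
Reactants: 5 (4-ethynylphenoxy)triisopropylsilane
Product: 6 B-[(E)-4-(triisopropylsilyloxy)styryl]-9-borabicyclo[3.3.1]nonane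
Conditions: 9-BBN-H (1 equiv B–H), 5 (2 equiv), THF, 0 °C → rt, argon; excess 5 distilled off under high vacuum and recovered
Reagents that add atoms: 9-borabicyclo[3.3.1]nonane, B1C2CCCC1CCC2
Why: Syn, anti-Markovnikov hydroboration of the terminal alkyne puts boron on the terminal carbon and gives the (E)-alkenylborane, and the excess of alkyne suppresses the second hydroboration to the 1,1-diboryl compound.

Step 6
Reactants: 7 7-methoxycoumarin; 6 B-[(E)-4-(triisopropylsilyloxy)styryl]-9-borabicyclo[3.3.1]nonane; 4 4-(triisopropylsilyloxy)benzyl bromide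
Product: 10 (3R,4R)-7-methoxy-3-[4-(triisopropylsilyloxy)benzyl]-4-[(E)-4-(triisopropylsilyloxy)styryl]chroman-2-one, via boron enolate 8 (not isolated), via lithium enolate 9 (not isolated)
Conditions: [Rh(OMe)(cod)]2 (3 mol% Rh), (S)-SEGPHOS (3.3 mol%), 6 (1.2 equiv), toluene, 80 °C; then THF, MeLi (1 equiv per boron), −78 °C; then 4 (1.5 equiv), DMPU, −78 → −20 °C
Reagents that add atoms: none
Why: Proposed new method: the (E)-alkenyl group should pass from boron to the (S)-SEGPHOS–rhodium(I) centre, the coumarin C3=C4 bond should insert into the Rh–alkenyl bond with the alkenyl group going to C4, and the resulting oxa-π-allyl rhodium should hand its enolate oxygen to a second molecule of 6, which regenerates Rh–alkenyl and leaves the O-boryl ketene acetal 8; MeLi then binds boron, freeing lithium enolate 9 and B-methyl-9-BBN, and 9 is benzylated at C3 by SN2 attack on 4. The closest known reaction type is the rhodium/bisphosphine-catalysed asymmetric 1,4-addition of B-aryl-9-BBN reagents to cyclic enones under aprotic conditions with alkylation of the boron enolate after alkyllithium activation, alongside the rhodium/SEGPHOS-catalysed asymmetric 1,4-arylation of coumarins with boronic acids; an alkenyl-9-BBN, a lactone-derived enolate and a benzyl halide have not been combined in this way. No ring is closed; the step forms C4–Cα and C3–CH2 on the existing pyranone. C4 is controlled by the chiral ligand, which differentiates the enantiotopic faces of the flat coumarin at the insertion, and C3 by the substrate, the bromide approaching the half-boat enolate anti to the pseudoaxial C4 styryl group, with the trans lactone also the more stable isomer at this epimerisable centre. The step needs 1,4- over 1,2-addition, retention of the E geometry and monoalkylation: a soft Rh–alkenyl adds only in conjugate fashion, B-to-Rh transfer and insertion retain the geometry of the alkenyl carbon, and low temperature with a modest excess of 4 limits proton exchange between 10 and 9.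

Step 7
Reactants: 10 (3R,4R)-7-methoxy-3-[4-(triisopropylsilyloxy)benzyl]-4-[(E)-4-(triisopropylsilyloxy)styryl]chroman-2-one; 11 1-bromo-2,4-dimethoxybenzene
Product: 13 (3R,4R)-2-(2,4-dimethoxyphenyl)-7-methoxy-3-[4-(triisopropylsilyloxy)benzyl]-4-[(E)-4-(triisopropylsilyloxy)styryl]chroman-2-ol, via 2,4-dimethoxyphenyllithium 12 (not isolated)
Conditions: 11, n-BuLi (1.0 equiv), THF, −78 °C; the solution is added slowly to 10, THF, −78 °C; aq. NH4Cl at −78 °C
Reagents that add atoms: none
Why: Bromine–lithium exchange gives the aryllithium, which adds once to the lactone carbonyl (organolithium addition to a lactone giving a lactol); with one equivalent at −78 °C the tetrahedral alkoxide, or the hindered electron-rich aryl ketone phenoxide if it opens, should resist a second addition, and C3 and C4 are not involved.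

Step 8
Reactants: 13 (3R,4R)-2-(2,4-dimethoxyphenyl)-7-methoxy-3-[4-(triisopropylsilyloxy)benzyl]-4-[(E)-4-(triisopropylsilyloxy)styryl]chroman-2-ol
Product: 14 (2R,3R,4R)-2-(2,4-dimethoxyphenyl)-7-methoxy-3-[4-(triisopropylsilyloxy)benzyl]-4-[(E)-4-(triisopropylsilyloxy)styryl]chroman
Conditions: Et3SiH, BF3·OEt2, CH2Cl2, −78 → −40 °C
Reagents that add atoms: none
Why: The Lewis acid ionises the hemiketal to the 2-aryl cyclic oxocarbenium ion, which the silane reduces (ionic reduction of a lactol, as in C-aryl glycoside synthesis); hydride should add pseudoaxially to the half-chair that carries the C3 benzyl and C4 styryl groups pseudoequatorially, so the C2 aryl group ends equatorial, trans to C3 and cis to C4, which is the 2R configuration.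

Step 9
Reactants: 14 (2R,3R,4R)-2-(2,4-dimethoxyphenyl)-7-methoxy-3-[4-(triisopropylsilyloxy)benzyl]-4-[(E)-4-(triisopropylsilyloxy)styryl]chroman
Product: 15 caraganin C, 4-{[(2R,3R,4R)-2-(2,4-dimethoxyphenyl)-4-[(E)-2-(4-hydroxyphenyl)ethenyl]-7-methoxy-3,4-dihydro-2H-chromen-3-yl]methyl}phenol
Conditions: TBAF, AcOH, THF, 0 °C → rt
Reagents that add atoms: none
Why: Fluoride cleaves both aryl triisopropylsilyl ethers (silyl ether deprotection), and the acetic acid buffer keeps the liberated phenols protonated so that the electron-rich flavan and the styryl alkene see no strongly basic medium; no stereocentre is touched.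

**Compound list**

1 | 4-hydroxybenzaldehyde | O=Cc1ccc(O)cc1 | starting material
2 | 4-(triisopropylsilyloxy)benzaldehyde | O=Cc1ccc(O[Si](C(C)C)(C(C)C)C(C)C)cc1 | intermediate
3 | [4-(triisopropylsilyloxy)phenyl]methanol | OCc1ccc(O[Si](C(C)C)(C(C)C)C(C)C)cc1 | intermediate
4 | 4-(triisopropylsilyloxy)benzyl bromide | BrCc1ccc(O[Si](C(C)C)(C(C)C)C(C)C)cc1 | intermediate
5 | (4-ethynylphenoxy)triisopropylsilane | C#Cc1ccc(O[Si](C(C)C)(C(C)C)C(C)C)cc1 | intermediate
6 | B-[(E)-4-(triisopropylsilyloxy)styryl]-9-borabicyclo[3.3.1]nonane | C1CC2CCCC(C1)B2/C=C/c1ccc(O[Si](C(C)C)(C(C)C)C(C)C)cc1 | intermediate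
7 | 7-methoxycoumarin | COc1ccc2ccc(=O)oc2c1 | starting material
8 | boron enolate, (R)-9-({7-methoxy-4-[(E)-4-(triisopropylsilyloxy)styryl]-4H-chromen-2-yl}oxy)-9-borabicyclo[3.3.1]nonane | COc1ccc2c(c1)OC(OB1C3CCCC1CCC3)=C[C@H]2/C=C/c1ccc(O[Si](C(C)C)(C(C)C)C(C)C)cc1 | intermediate (not isolated)
9 | lithium enolate, lithium (R)-7-methoxy-4-[(E)-4-(triisopropylsilyloxy)styryl]-4H-chromen-2-olate | COc1ccc2c(c1)OC(O[Li])=C[C@H]2/C=C/c1ccc(O[Si](C(C)C)(C(C)C)C(C)C)cc1 | intermediate (not isolated)
10 | (3R,4R)-7-methoxy-3-[4-(triisopropylsilyloxy)benzyl]-4-[(E)-4-(triisopropylsilyloxy)styryl]chroman-2-one | COc1ccc2c(c1)OC(=O)[C@H](Cc1ccc(O[Si](C(C)C)(C(C)C)C(C)C)cc1)[C@H]2/C=C/c1ccc(O[Si](C(C)C)(C(C)C)C(C)C)cc1 | intermediate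
11 | 1-bromo-2,4-dimethoxybenzene | COc1ccc(Br)c(OC)c1 | starting material
12 | 2,4-dimethoxyphenyllithium | [Li]c1ccc(OC)cc1OC | intermediate (not isolated)
13 | (3R,4R)-2-(2,4-dimethoxyphenyl)-7-methoxy-3-[4-(triisopropylsilyloxy)benzyl]-4-[(E)-4-(triisopropylsilyloxy)styryl]chroman-2-ol (C2 epimers, in equilibrium with the open ketone) | COc1ccc2c(c1)OC(O)(c1ccc(OC)cc1OC)[C@H](Cc1ccc(O[Si](C(C)C)(C(C)C)C(C)C)cc1)[C@H]2/C=C/c1ccc(O[Si](C(C)C)(C(C)C)C(C)C)cc1 | intermediate
14 | (2R,3R,4R)-2-(2,4-dimethoxyphenyl)-7-methoxy-3-[4-(triisopropylsilyloxy)benzyl]-4-[(E)-4-(triisopropylsilyloxy)styryl]chroman | COc1ccc2c(c1)O[C@@H](c1ccc(OC)cc1OC)[C@H](Cc1ccc(O[Si](C(C)C)(C(C)C)C(C)C)cc1)[C@H]2/C=C/c1ccc(O[Si](C(C)C)(C(C)C)C(C)C)cc1 | intermediate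
15 | caraganin C | COc1ccc2c(c1)O[C@@H](c1ccc(OC)cc1OC)[C@H](Cc1ccc(O)cc1)[C@H]2/C=C/c1ccc(O)cc1 | target

**Step count**

Total: 9 steps. Longest linear sequence: 7 steps (1 → 2 → 5 → 6 → 10 → 13 → 14 → 15, steps 1, 4, 5, 6, 7, 8, 9).

**Steps most likely to fail**

1. Step 6. Insertion into the coumarin, whose enoate is made electron-rich by the 7-methoxy group, may be slow. Turnover may stall if the rhodium enolate of the aryl lactone does not transfer to boron. On activation the aryl ester enolate may open to a ketene phenoxide or be alkylated twice. The fallback separates the two bond formations and uses known chemistry; it sets out from 5 and 7 and comes back at 10. Hydroboration of 5 with catecholborane (THF, 70 °C) should give the alkenyl catechol boronate 2-{(E)-2-[4-(triisopropylsilyloxy)phenyl]ethenyl}-1,3,2-benzodioxaborole F1. Its rhodium-catalysed asymmetric conjugate addition to 7 under protic conditions (Rh(acac)(C2H4)2, (S)-SEGPHOS, dioxane/H2O, Et3N, 60 °C, mildly acidic work-up), where the rhodium enolate is simply protonated, should give (S)-7-methoxy-4-[(E)-4-(triisopropylsilyloxy)styryl]chroman-2-one F2. This has the same spatial arrangement at C4 as 10; the descriptor differs only because C3 is unsubstituted. Deprotonation of F2 with LiHMDS (THF, −78 °C) and alkylation with 4 anti to the C4 group should then give 10.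

2. Step 8. Hydride may be delivered to the wrong face if the cation reacts through the half-chair with both side arms pseudoaxial, which would give the 2,3-cis epimer. C3 may lose its configuration through reversible deprotonation to the 4H-chromene. The electron-rich benzylic C2–O bond of the product may ionise and be reduced a second time. The fallback sets out from 13 and comes back at 14. NaBH4 (MeOH/THF, 0 °C) should reduce the open ketone tautomer of 13 to the benzylic alcohol (1RS,2R,3R,4E)-1-(2,4-dimethoxyphenyl)-3-(2-hydroxy-4-methoxyphenyl)-2-[4-(triisopropylsilyloxy)benzyl]-5-[4-(triisopropylsilyloxy)phenyl]pent-4-en-1-ol F3. A catalytic amount of PPTS (CH2Cl2, 0 °C → rt) should ionise the 2,4-dimethoxybenzylic alcohol, and the phenol should trap the cation (cyclodehydration to a flavan). Because this closure is reversible, it should settle on the all-equatorial 2,3-trans-2,4-cis isomer 14 whatever the carbinol configuration, and no hydride source is present to over-reduce.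

3. Step 7. The tetrahedral intermediate may collapse to the ketone phenoxide and take up a second aryllithium, or the basic aryllithium may enolise the lactone and erode C3. The fallback sets out from 10 and comes back at 13. Aminolysis of the aryl lactone with N,O-dimethylhydroxylamine hydrochloride and i-PrMgCl (THF, −20 °C) should give the ring-opened amide (2R,3R,4E)-3-(2-hydroxy-4-methoxyphenyl)-N-methoxy-N-methyl-2-[4-(triisopropylsilyloxy)benzyl]-5-[4-(triisopropylsilyloxy)phenyl]pent-4-enamide F4. After deprotonation of its phenol with i-PrMgCl, addition of 12 at −78 °C (Weinreb ketone synthesis) should stop at the chelated tetrahedral intermediate, which cannot accept a second aryl group. Work-up releases the ketone, which is the open tautomer of 13.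

**Further compounds**

F1 | step 6 | 2-{(E)-2-[4-(triisopropylsilyloxy)phenyl]ethenyl}-1,3,2-benzodioxaborole | B1(/C=C/c2ccc(O[Si](C(C)C)(C(C)C)C(C)C)cc2)Oc2ccccc2O1
F2 | step 6 | (S)-7-methoxy-4-[(E)-4-(triisopropylsilyloxy)styryl]chroman-2-one | COc1ccc2c(c1)OC(=O)C[C@H]2/C=C/c1ccc(O[Si](C(C)C)(C(C)C)C(C)C)cc1
F3 | step 8 | (1RS,2R,3R,4E)-1-(2,4-dimethoxyphenyl)-3-(2-hydroxy-4-methoxyphenyl)-2-[4-(triisopropylsilyloxy)benzyl]-5-[4-(triisopropylsilyloxy)phenyl]pent-4-en-1-ol | COc1ccc(c(O)c1)[C@H](/C=C/c1ccc(O[Si](C(C)C)(C(C)C)C(C)C)cc1)[C@@H](Cc1ccc(O[Si](C(C)C)(C(C)C)C(C)C)cc1)C(O)c1ccc(OC)cc1OC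
F4 | step 7 | (2R,3R,4E)-3-(2-hydroxy-4-methoxyphenyl)-N-methoxy-N-methyl-2-[4-(triisopropylsilyloxy)benzyl]-5-[4-(triisopropylsilyloxy)phenyl]pent-4-enamide | COc1ccc(c(O)c1)[C@H](/C=C/c1ccc(O[Si](C(C)C)(C(C)C)C(C)C)cc1)[C@@H](Cc1ccc(O[Si](C(C)C)(C(C)C)C(C)C)cc1)C(=O)N(C)OC
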